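Slowness is the first thing you meet here: at 6.00 d east still held 51.6% of its substrate, so this ledger is kept in days.

| flask | substrate | reagent in the second phase | remark | time | volume of the second phase over the first |
|---|---|---|---|---|---|
| east | 3 M | 1.9 M | run made earlier |  |  |
| flask | 3.0 M | 3.90 M |  | 6.0 d | 2.0 |

east run (percent of the substrate charged)

| time / d | target / % | substrate / % |
|---|---|---|
| 1.04 | 12.5 | 82.0 |
| 2.08 | 20.9 | 70.9 |
| 3.00 | 23.5 | 64.0 |
| 4.00 | 24.4 | 58.8 |
| 5.00 | 24.3 | 54.9 |
| 6.00 | 23.3 | 51.6 |

(readings scatter by 1 percentage point)

- in the second phase: reagent in the second phase; everything else is in the first
- charges count per volume of the first phase; a concentration in a rate is the amount of a species over the volume of its own phase; every rate counts per litre of the first phase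
- on the list of suspects stand: reagent in the reaction phase <-> reagent in the second phase; substrate + reagent in the reaction phase -> target; target <-> isomer of the product; 2 reagent in the reaction phase -> homo dimer; target -> over-reaction product
- the earlier runs hold the two phases in the same ratio of volumes as the flask asked about

- ochre: doubling the amount of reagent in the second phase, all else as stated
- violet: doubling the transfer coefficient of the reagent in the second phase, all else as stated

* target at 6.0 d, in percent of the substrate charged
* the change that raises the amount of target at 6.0 d, in percent of the substrate charged most ("none" if none brings more than 2 percentage points) (ochre / violet / none)
* amount of target at 6.0 d, in percent of the substrate charged, after ochre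

In the flask substrate, at 3.0 M, is less than the 3.90 M of reagent in the second phase, so substrate is the limiting reagent and the ledger follows it.

Start with east, which had consumed 48.4% of its substrate and showed 23.3% as target, a ratio of 0.481. This ratio, target present over substrate consumed at the same age, I call the kept share. I carry it to the flask at equal age, since the suspected steps that take target away use no reagent.

The next entry is substrate left. I take the rate as k·c(substrate)·c(reagent), with the reagent falling one for one with substrate, and work in logarithms. East then gives k = 0.119 /M/d, and the same integrated law leaves the flask 20.4% of its substrate at 6.0 d.

| Entry, of substrate charged | east, read | flask, my reckoning |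
|---|---|---|
| substrate left | 51.6% | 20.4% |
| target | 23.3% | 38.3% |
| isomer of the product or over-reaction product | 25.1% | 41.3% |

At the kept share, the substrate left in the flask is worth 9.8 percentage points of target against the margin of 2 points, so I would take ochre.

The forecast, working from east by its own route, read the lost target as “a quick isomer equilibrium (isomer ≈ 0.2 × target) plus over-reaction at about 0.17/d on target”. It gave 37%, slightly below mine, chose ochre, and put target after it at 41.5%.

The simulation gives 37.6% and names ochre, which gains 5.5 points against −0.015 points for violet, with 43.1% after ochre.

    reagent in the reaction phase ⇌ reagent in the second phase, rate k1*([reagent in the reaction phase] - [reagent in the second phase]/K1) per volume of the first phase (partition coefficient = 2.60, kL = 1.60 /h)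
    substrate + reagent in the reaction phase → target (k = 0.0338 /M/h)
    target ⇌ isomer of the product (K = 0.220, k = 0.0456 /h)
    2 reagent in the reaction phase → homo dimer (k = 0.0114 /M/h)
    target → over-reaction product (k = 0.00658 /h)

The flask has 22% of its substrate left, so the kept share gives 37.5%. A neighbour flask with 0.75 M of substrate has 9.9% left, the share gives 43.3%, and that flask stands at 43.2%. Part of the reason the flask still shows so much target is the way back from isomer of the product to target, acting together with the reading at 6.0 d rather than at 60.0 d: without the way back the flask gives 3.54% of target rather than 37.6%, and read at the later time it gives 0.341%.

The runs were computed on assumed constants.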